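**Plan**

1. Last bonds cut first: the two aryl C–Cl bonds (C5 of ring A, C5 of ring B), then the C3–CHO bond of ring A. This leaves the depside of orsellinic acid with methyl 2,4-dihydroxy-3,6-dimethylbenzoate.
2. Central cut, two bonds in one operation: the depside C(=O)–O bond to O-4 of ring B and the C1–C6 bond of ring A. Ring A unfolds into a 3,5,7-trioxooctanoyl chain, an acylketene masked as a diketo-dioxinone.
3. Enabling feature: ring A is a 2,4-dihydroxy-6-methylbenzoyl unit (carboxyl carbon on C1, oxygen on C2 and C4, methyl on C6) whose carboxyl carbon is bound to O-4 of ring B, so one linear C8 acyl chain supplies the ester carbonyl and all six ring A carbons. C3 and C5 of ring A and C5 of ring B are the only aromatic CH positions and take CHO and Cl afterwards.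
4. The chain is cut at two CH2–C(=O) bonds, back to 2,2,6-trimethyl-1,3-dioxin-4-one, acetyl chloride and N-methoxy-N-methylacetamide.
5. Forward: two acylations build the chain; ring B is bought intact; the chain is joined to O-4 of ring B and ring A closes and aromatizes on that ester in the same pot; formylation and double chlorination finish.
6. Stereochemistry: none to set, since the target has no stereocentre and no stereogenic double bond.

Key step: step 3

Remark on numbering: ring A is the benzoyl ring (C1 bears the depside carbonyl, then 2-OH, 3-CHO, 4-OH, 5-Cl, 6-Me) and ring B is the methyl benzoate ring (C1 CO2Me, 2-OH, 3-Me, 4-O-acyl, 5-Cl, 6-Me). The open-chain precursor of ring A is counted from the ester carbonyl (chain C1) to the terminal methyl (chain C8).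

**Route**

Step 1
Reactants: 1 2,2,6-trimethyl-4H-1,3-dioxin-4-one; 2 acetyl chloride
Product: 3 2,2-dimethyl-6-(2-oxopropyl)-4H-1,3-dioxin-4-one
Conditions: 1 (2.0 equiv), LiN(SiMe3)2 (2.1 equiv), THF, −78 °C; AcCl (1.0 equiv), −78 °C; aq NH4Cl
Reagents that add atoms: acetyl chloride (2), CC(Cl)=O
Why: Vinylogous Claisen-type C-acylation, in which the lithium dienolate of 1 attacks the acid chloride through its exocyclic carbon and the more acidic keto-dioxinone formed is deprotonated at once by the second equivalent of dienolate, which should prevent a second acylation and returns 1 for recovery.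

Step 2
Reactants: 3 2,2-dimethyl-6-(2-oxopropyl)-4H-1,3-dioxin-4-one; 4 N-methoxy-N-methylacetamide
Product: 5 6-(2,4-dioxopentyl)-2,2-dimethyl-4H-1,3-dioxin-4-one
Conditions: LiN(iPr)2 (2.5 equiv), THF, −78 °C; 4 (1.1 equiv), −78 to −20 °C; 1 M HCl quench
Reagents that add atoms: N-methoxy-N-methylacetamide (4), CON(C)C(C)=O
Why: Dianion Claisen acylation with a Weinreb amide, in which the second deprotonation occurs at the terminal methyl ketone, this last-formed carbanion is the most nucleophilic site, and the chelated tetrahedral adduct releases the new ketone only on acidic quench, so over-addition and premature cyclization of the polycarbonyl chain should both be avoided.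

Step 3
Reactants: 5 6-(2,4-dioxopentyl)-2,2-dimethyl-4H-1,3-dioxin-4-one; 6 methyl 2,4-dihydroxy-3,6-dimethylbenzoate
Product: 10 methyl 4-[(2,4-dihydroxy-6-methylbenzoyl)oxy]-2-hydroxy-3,6-dimethylbenzoate (desformylatranorin), via acylketene 7 (not isolated), via triketo ester 8 (not isolated), via aldol adduct 9 (not isolated)
Conditions: 6 (1.5 equiv), PhMe, 110 °C, slow addition of 5; cool to 0 °C, Et3N (2 equiv), PhMe/CH2Cl2, 0 °C to rt; then CF3CO2H, rt
Reagents that add atoms: none
Why: Proposed new method: at 110 °C the dioxinone ring of 5 should lose acetone by retro-[4+2] cleavage to give acylketene 7, whose ketene carbon is captured by the 4-OH of 6 to form the depside C(=O)–O bond in aryl triketo ester 8, after which Et3N generates the chain C2 enolate that adds to the chain C7 methyl ketone to give carbinol 9, and CF3CO2H removes water so that the two remaining ketones enolize to the aromatic 2,4-dihydroxy-6-methylbenzoate. The closest known reaction type is the thermolysis of diketo-dioxinones in the presence of alcohols followed by aldol aromatization to alkyl resorcylates, together with the capture of dioxinone-derived acetylketene by phenols to give aryl acetoacetates; what is new is the combination, a phenol as trap for the triketo acylketene and aromatization on an aryl ester. Ring A closes by a 6-exo-trig aldol addition (chain C2 to chain C7, the later ring A C1–C6 bond) in which the enolate double bond C2=C3 lies inside the new ring (enolendo with respect to the C3 ketone), a stereoelectronically favoured mode. No stereocentre is created in the product, since both centres of 9 are erased on aromatization. Two selectivities are needed: capture at O-4 and not O-2 of 6, secured because the 2-OH is held in a hydrogen bond to the neighbouring CO2Me and has two ortho substituents while the 4-OH has a free ortho CH, and C-aldol closure in place of loss of the phenol by lactonization to a 4-hydroxy-2-pyranone or by Claisen closure, secured by a weak amine base in a non-nucleophilic medium at low temperature and by the excess of 6, which recaptures any ketene re-formed from 8 by E1cB elimination.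

Step 4
Reactants: 10 desformylatranorin; 11 dichloromethyl methyl ether
Product: 12 methyl 4-[(3-formyl-2,4-dihydroxy-6-methylbenzoyl)oxy]-2-hydroxy-3,6-dimethylbenzoate (atranorin)
Conditions: Cl2CHOMe (1.2 equiv), TiCl4 (4 equiv), CH2Cl2, −20 to 0 °C; then ice, 1 M HCl
Reagents that add atoms: dichloromethyl methyl ether (11), COC(Cl)Cl
Why: Rieche formylation, in which TiCl4 binds the ring A phenol oxygens and delivers the chloro(methoxy)carbenium ion to the carbon between them (C3, ortho to both OH groups) while C5 of ring A is flanked by the 6-methyl group and C5 of ring B has no ortho hydroxyl, the ArCH(Cl)OMe intermediate being hydrolysed to the aldehyde on work-up and the two esters expected to survive at or below 0 °C.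

Step 5
Reactants: 12 atranorin; 13 sulfuryl chloride
Product: 14 methyl 3-chloro-4-[(3-chloro-5-formyl-4,6-dihydroxy-2-methylbenzoyl)oxy]-6-hydroxy-2,5-dimethylbenzoate (target, CNP0249536.0)
Conditions: SO2Cl2 (2.3 equiv), CH2Cl2/Et2O, 0 °C to rt, dark
Reagents that add atoms: sulfuryl chloride (13), O=S(=O)(Cl)Cl
Why: Electrophilic aromatic chlorination of phenols with SO2Cl2, for which the only aromatic CH positions left are C5 of ring A (ortho to the 4-OH, para to the 2-OH) and C5 of ring B (para to the 2-OH), so exhaustive chlorination needs no site control and ionic conditions in the dark should leave the formyl group and the benzylic methyl groups untouched.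

**Compound list**

1 | 2,2,6-trimethyl-4H-1,3-dioxin-4-one | CC1=CC(=O)OC(C)(C)O1 | starting material
2 | acetyl chloride | CC(Cl)=O | starting material
3 | 2,2-dimethyl-6-(2-oxopropyl)-4H-1,3-dioxin-4-one (keto-dioxinone) | CC(=O)CC1=CC(=O)OC(C)(C)O1 | intermediate
4 | N-methoxy-N-methylacetamide | CON(C)C(C)=O | starting material
5 | 6-(2,4-dioxopentyl)-2,2-dimethyl-4H-1,3-dioxin-4-one (diketo-dioxinone) | CC(=O)CC(=O)CC1=CC(=O)OC(C)(C)O1 | intermediate
6 | methyl 2,4-dihydroxy-3,6-dimethylbenzoate (atraric acid, ring B) | COC(=O)c1c(C)cc(O)c(C)c1O | starting material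
7 | oct-1-ene-1,3,5,7-tetrone (acylketene, not isolated) | CC(=O)CC(=O)CC(=O)C=C=O | intermediate
8 | methyl 2-hydroxy-3,6-dimethyl-4-[(3,5,7-trioxooctanoyl)oxy]benzoate (aryl triketo ester, not isolated) | COC(=O)c1c(C)cc(OC(=O)CC(=O)CC(=O)CC(C)=O)c(C)c1O | intermediate
9 | methyl 2-hydroxy-4-[(2-hydroxy-2-methyl-4,6-dioxocyclohexane-1-carbonyl)oxy]-3,6-dimethylbenzoate (aldol adduct, mixture of stereoisomers, both centres erased in the same step, not isolated) | COC(=O)c1c(C)cc(OC(=O)C2C(=O)CC(=O)CC2(C)O)c(C)c1O | intermediate
10 | methyl 4-[(2,4-dihydroxy-6-methylbenzoyl)oxy]-2-hydroxy-3,6-dimethylbenzoate (desformylatranorin) | COC(=O)c1c(C)cc(OC(=O)c2c(C)cc(O)cc2O)c(C)c1O | intermediate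
11 | dichloromethyl methyl ether | COC(Cl)Cl | starting material
12 | methyl 4-[(3-formyl-2,4-dihydroxy-6-methylbenzoyl)oxy]-2-hydroxy-3,6-dimethylbenzoate (atranorin) | COC(=O)c1c(C)cc(OC(=O)c2c(C)cc(O)c(C=O)c2O)c(C)c1O | intermediate
13 | sulfuryl chloride | O=S(=O)(Cl)Cl | starting material
14 | methyl 3-chloro-4-[(3-chloro-5-formyl-4,6-dihydroxy-2-methylbenzoyl)oxy]-6-hydroxy-2,5-dimethylbenzoate (CNP0249536.0) | COC(=O)c1c(C)c(Cl)c(OC(=O)c2c(C)c(Cl)c(O)c(C=O)c2O)c(C)c1O | target

**Step count**

Total steps: 5. Longest linear sequence: 5 steps (1 to 3 to 5 to 10 to 12 to 14).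

**Steps most likely to fail**

Step 3 (carries the label "Proposed new method:"). The aryl triketo ester may lose its phenol faster than it closes by aldol addition, through lactonization to a pyranone, Claisen closure, or E1cB return to the ketene. The ketene may also be captured by its own enol before the phenol adds.
Fallback by known chemistry, setting out from 6 and rejoining the route at 10: purchased 2,4-dihydroxy-6-methylbenzoic acid (orsellinic acid) F1 would be perbenzylated (BnBr, K2CO3, DMF) to benzyl 2,4-bis(benzyloxy)-6-methylbenzoate F2. The hindered benzyl ester would be saponified (KOH, aqueous DMSO, 90 °C) to 2,4-bis(benzyloxy)-6-methylbenzoic acid F3. This acid would be condensed with 6 through its mixed trifluoroacetic anhydride ((CF3CO)2O, toluene, rt), the classical depside esterification, which acylates the unchelated 4-OH of 6, to give methyl 4-{[2,4-bis(benzyloxy)-6-methylbenzoyl]oxy}-2-hydroxy-3,6-dimethylbenzoate F4. Hydrogenolysis (H2, Pd/C, EtOAc) would remove both benzyl ethers and deliver 10.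

Step 4. Site selectivity on ring A may be poor, with formylation at C5 competing with C3, or double formylation.
Fallback, setting out from 10 and rejoining the route at 14: the competing position would be occupied first by the chlorine it must carry in the end. One equivalent of SO2Cl2 (Et2O, 0 °C) should chlorinate mainly at C5 of ring A, the position para to the 2-OH that orsellinates normally prefer, to give methyl 4-[(3-chloro-4,6-dihydroxy-2-methylbenzoyl)oxy]-2-hydroxy-3,6-dimethylbenzoate F5. Rieche formylation (Cl2CHOMe, TiCl4, CH2Cl2) could then only take the carbon between the two hydroxyls and would give methyl 4-[(3-chloro-5-formyl-4,6-dihydroxy-2-methylbenzoyl)oxy]-2-hydroxy-3,6-dimethylbenzoate (chloroatranorin) F6. A further charge of SO2Cl2 would chlorinate C5 of ring B and give 14.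

Step 5. Chlorination of the less activated ring B may stall, and forcing it may bring on oxidation of the formyl group or radical chlorination of the benzylic methyl groups.
Fallback, setting out from 6 and rejoining the route at 14: the ring B chlorine would be installed while that ring still has two free hydroxyls. SO2Cl2 (1 equiv, Et2O, 0 °C) would convert 6 at its only free position into methyl 3-chloro-4,6-dihydroxy-2,5-dimethylbenzoate F7. Thermolysis of 5 in the presence of F7 under the conditions of step 3 would proceed through acylketene 7, methyl 3-chloro-6-hydroxy-2,5-dimethyl-4-[(3,5,7-trioxooctanoyl)oxy]benzoate F8 and methyl 3-chloro-6-hydroxy-4-[(2-hydroxy-2-methyl-4,6-dioxocyclohexane-1-carbonyl)oxy]-2,5-dimethylbenzoate F9 to give methyl 3-chloro-4-[(2,4-dihydroxy-6-methylbenzoyl)oxy]-6-hydroxy-2,5-dimethylbenzoate F10. Rieche formylation as in step 4 would give methyl 3-chloro-4-[(3-formyl-2,4-dihydroxy-6-methylbenzoyl)oxy]-6-hydroxy-2,5-dimethylbenzoate F11. One equivalent of SO2Cl2 would then chlorinate the single remaining CH (C5 of ring A) and give 14.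

**Further compounds**

F1 | step 3 | 2,4-dihydroxy-6-methylbenzoic acid (orsellinic acid, purchased) | Cc1cc(O)cc(O)c1C(=O)O
F2 | step 3 | benzyl 2,4-bis(benzyloxy)-6-methylbenzoate | Cc1cc(OCc2ccccc2)cc(OCc2ccccc2)c1C(=O)OCc1ccccc1
F3 | step 3 | 2,4-bis(benzyloxy)-6-methylbenzoic acid | Cc1cc(OCc2ccccc2)cc(OCc2ccccc2)c1C(=O)O
F4 | step 3 | methyl 4-{[2,4-bis(benzyloxy)-6-methylbenzoyl]oxy}-2-hydroxy-3,6-dimethylbenzoate | COC(=O)c1c(C)cc(OC(=O)c2c(C)cc(OCc3ccccc3)cc2OCc4ccccc4)c(C)c1O
F5 | step 4 | methyl 4-[(3-chloro-4,6-dihydroxy-2-methylbenzoyl)oxy]-2-hydroxy-3,6-dimethylbenzoate | COC(=O)c1c(C)cc(OC(=O)c2c(C)c(Cl)c(O)cc2O)c(C)c1O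
F6 | step 4 | methyl 4-[(3-chloro-5-formyl-4,6-dihydroxy-2-methylbenzoyl)oxy]-2-hydroxy-3,6-dimethylbenzoate (chloroatranorin) | COC(=O)c1c(C)cc(OC(=O)c2c(C)c(Cl)c(O)c(C=O)c2O)c(C)c1O
F7 | step 5 | methyl 3-chloro-4,6-dihydroxy-2,5-dimethylbenzoate | COC(=O)c1c(C)c(Cl)c(O)c(C)c1O
F8 | step 5 | methyl 3-chloro-6-hydroxy-2,5-dimethyl-4-[(3,5,7-trioxooctanoyl)oxy]benzoate | COC(=O)c1c(C)c(Cl)c(OC(=O)CC(=O)CC(=O)CC(C)=O)c(C)c1O
F9 | step 5 | methyl 3-chloro-6-hydroxy-4-[(2-hydroxy-2-methyl-4,6-dioxocyclohexane-1-carbonyl)oxy]-2,5-dimethylbenzoate | COC(=O)c1c(C)c(Cl)c(OC(=O)C2C(=O)CC(=O)CC2(C)O)c(C)c1O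
F10 | step 5 | methyl 3-chloro-4-[(2,4-dihydroxy-6-methylbenzoyl)oxy]-6-hydroxy-2,5-dimethylbenzoate | COC(=O)c1c(C)c(Cl)c(OC(=O)c2c(C)cc(O)cc2O)c(C)c1O
F11 | step 5 | methyl 3-chloro-4-[(3-formyl-2,4-dihydroxy-6-methylbenzoyl)oxy]-6-hydroxy-2,5-dimethylbenzoate | COC(=O)c1c(C)c(Cl)c(OC(=O)c2c(C)cc(O)c(C=O)c2O)c(C)c1O
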